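The closed, stirred vessels on the bench each hold starting material that gives a target, and the target readings run differently with the charge.

| flask | starting material | remark | time |
|---|---|---|---|
| maple | 0.018 M | run made earlier |  |
| oak | 0.072 M | run made earlier |  |
| cedar | 0.29 M | run made earlier |  |
| noon | 0.020 M |  | 3.0 h |
| autumn | 0.040 M |  | 3.0 h |
| winter | 0.080 M |  | 3.0 h |
| dusk | 0.15 M |  | 3.0 h |
| spring | 0.30 M |  | 3.0 h |

- maple (time / min: target / %): 8.00: 0; 15.0: 3; 25.0: 3; 50.0: 0; 90.0: 0
- oak (time / min: target / %): 20.0: 4; 40.0: 1; 50.0: 5; 80.0: 11; 90.0: 13
- cedar (time / min: target / %): 8.00: 0; 25.0: 55; 40.0: 27; 60.0: 10; 90.0: 4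

(standard deviation of a reading: 2 percentage points)

- "hardly changes" means that all values lie within two and a half points (for a concentration: within two and a half percent of the largest)

* [target] at the end for noon, autumn, winter, dusk, spring, in this order
* how that number moves from the first to the last of them (rises, then falls / hardly changes / falls all the way / falls, then rises / rises all the way)

Here is the note for whoever takes over. Leave the volume alone, since our reckoning rests on the charges as they stand. Cedar's tail shows target being lost first-order at 0.0497 /min, a half-life of 13.9 min, which is short against the time asked. Oak's rise, with that loss added back, gives a growth constant of 1.02 /M/min. Target thus multiplies itself, pseudo-first-order at a given c(starting material), with net rate constant kg·c(starting material) − kd. Both are readings and carry their scatter. We read kd/kg as 0.0486 M and call this c(starting material), at which gain equals loss, the ignition threshold.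

Now the two ends. At the low end, noon lies below the threshold, so we expect little target, as in maple, whose readings stayed between 0% and 3%. At the high end, spring should burst as early as cedar, whose charge is close. Taking cedar's reading of 55% at 25.0 min for spring, decay until 180 min leaves spring, by our estimate, about 7.49 × 10⁻⁵ M. Joining the ends, we expect the end value to rise, then fall, with winter, the first charge above the threshold, burning latest and ending highest.

The forecast, from a threshold of 0.04 M against our 0.0486 M and the view that the flask “behaves like an epidemic”, gives 1.000 × 10⁻⁵ M, 3.000 × 10⁻⁴ M, 0.0027 M, 3.000 × 10⁻⁴ M, 1.000 × 10⁻⁴ M: rises, then falls.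

The flasks give 1.62 × 10⁻⁴ M, 7.67 × 10⁻⁴ M, 9.11 × 10⁻⁴ M, 6.33 × 10⁻⁵ M, 8.99 × 10⁻⁶ M: rises, then falls.

    starting material + target → 2 target (k = 0.0257 /M/s)
    starting material → target (k = 5.54 × 10⁻⁶ /s)
    target → over-reaction product (k = 0.00110 /s)

Winter ends highest, and the row turns at 0.059 M, above our threshold of 0.0486 M. Winter has 22.7% of its starting material left at the end, so c(starting material) is 0.0181 M, below the threshold: by our net rate constant, its target is shrinking by then. Autumn, charged at 0.040 M, started below the threshold, and its target went from 2.06% after 1.50 h to 1.92% after 3.00 h.

All runs were generated by integration for an exercise; noise was put on by code.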